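The route hinges on disconnecting the O1–C8a bond of unit 1, the flavone whose ring B is methoxylated. In ring A, C8a is flanked by the acylated C4a and by C8, which carries the central aryl ring; a fluorine installed on C8a therefore predetermines the 8-aryl (never 6-aryl) connectivity. In a single operation the enolate oxygen of a 1-(2-fluoroaryl)-1,3-diketone replaces that fluorine and closes ring C of unit 1. The cyclization substrate is a fully benzylated diketone: ring A bears fluorine, a 2-benzyloxy-5-bromophenyl group and two benzyloxy groups, and the bromide is kept as the handle from which the apigenin unit is built afterwards.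

Key step: step 7

Remark: the target has no stereocentre and its SMILES defines no axial configuration, so the C8–aryl axis is built without stereocontrol.
Remark: 4-bromo-2-iodoanisole, methyl vanillate and 2,4,6-trihydroxyacetophenone are taken as purchasable.
Remark: the acetyl group is introduced while all oxygens are still methyl ethers, so no benzyl ether meets a strong Lewis acid. The central-ring oxygen is benzylated before the cyclization, so it cannot attack the C–F bond.

Step 1
Reactants: 1 1-fluoro-3,5-dimethoxybenzene; 2 4-bromo-2-iodoanisole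
Product: 5 5'-bromo-2-fluoro-2',4,6-trimethoxy-1,1'-biphenyl, via aryllithium 3 (not isolated), via arylzinc chloride 4 (not isolated)
Conditions: lithium 2,2,6,6-tetramethylpiperidide (from n-BuLi and the amine), THF, −78 °C; ZnCl2, −78 °C to rt; then 2, Pd(PPh3)4, THF, 55 °C
Reagents that add atoms: none
Why: Directed ortho-metalation should remove the most acidic ring proton, the one flanked by fluorine and methoxy; zincation at −78 °C forestalls loss of LiF to an aryne, and the Negishi coupling should engage the C–I bond of 2 well before its C–Br bond.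

Step 2
Reactants: 5 5'-bromo-2-fluoro-2',4,6-trimethoxy-1,1'-biphenyl
Product: 6 1-[3-(5-bromo-2-methoxyphenyl)-2-fluoro-4,6-dimethoxyphenyl]ethan-1-one
Conditions: AcCl, AlCl3, CH2Cl2, 0 °C
Reagents that add atoms: acetyl chloride, CC(=O)Cl
Why: Friedel–Crafts acylation should go to the ring A carbon that is para to one methoxy and flanked only by fluorine, since this site is more activated and less crowded than the carbon between the two methoxy groups, and the bromoanisole ring is deactivated by bromine.

Step 3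
Reactants: 6 1-[3-(5-bromo-2-methoxyphenyl)-2-fluoro-4,6-dimethoxyphenyl]ethan-1-one
Product: 7 1-[3-(5-bromo-2-hydroxyphenyl)-2-fluoro-4,6-dihydroxyphenyl]ethan-1-one
Conditions: BBr3, CH2Cl2, −78 °C to rt; then H2O
Reagents that add atoms: none
Why: BBr3 ether cleavage (Lewis acid–base adduct, then bromide SN2 attack at methyl) should remove all three methyl groups and leave the ketone, the C–F bond and the C–Br bond untouched.

Step 4
Reactants: 7 1-[3-(5-bromo-2-hydroxyphenyl)-2-fluoro-4,6-dihydroxyphenyl]ethan-1-one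
Product: 8 1-[4,6-bis(benzyloxy)-3-(2-benzyloxy-5-bromophenyl)-2-fluorophenyl]ethan-1-one
Conditions: BnBr (excess), K2CO3, DMF, rt then 50 °C
Reagents that add atoms: benzyl bromide, BrCc1ccccc1
Why: Williamson etherification; at ambient temperature intermolecular O-benzylation should far outpace a five-membered SNAr closure of the central-ring phenoxide onto C–F, and the hydrogen-bonded ortho-hydroxyl is benzylated on warming once that oxygen is capped.

Step 5
Reactants: 9 methyl vanillate
Product: 10 methyl 4-(benzyloxy)-3-methoxybenzoate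
Conditions: BnBr, K2CO3, DMF, 60 °C
Reagents that add atoms: benzyl bromide, BrCc1ccccc1
Why: Williamson etherification of the only phenol, with the methyl ester inert to carbonate.

Step 6
Reactants: 8 1-[4,6-bis(benzyloxy)-3-(2-benzyloxy-5-bromophenyl)-2-fluorophenyl]ethan-1-one; 10 methyl 4-(benzyloxy)-3-methoxybenzoate
Product: 12 1-[4,6-bis(benzyloxy)-3-(2-benzyloxy-5-bromophenyl)-2-fluorophenyl]-3-(4-benzyloxy-3-methoxyphenyl)propane-1,3-dione, via lithium enolate 11 (not isolated)
Conditions: LiN(SiMe3)2 (excess), THF, −78 °C; then 10, −78 °C to 40 °C; 1 M HCl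
Reagents that add atoms: none
Why: Crossed Claisen condensation of the methyl ketone enolate with a non-enolizable aryl ester, driven by deprotonation of the diketone; the tightly chelated lithium diketonate in THF should not yet displace fluoride, so 12 can be isolated.

Step 7
Reactants: 12 1-[4,6-bis(benzyloxy)-3-(2-benzyloxy-5-bromophenyl)-2-fluorophenyl]-3-(4-benzyloxy-3-methoxyphenyl)propane-1,3-dione
Product: 13 5,7-bis(benzyloxy)-8-[2-(benzyloxy)-5-bromophenyl]-2-[4-(benzyloxy)-3-methoxyphenyl]-4H-chromen-4-one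
Conditions: K2CO3, DMF, 80 °C
Reagents that add atoms: none
Why: Carbonate removes a proton from the diketone CH2; the enolate then attacks the fluorinated carbon C8a through the oxygen on the ring B-bearing carbon, and the anionic σ-adduct, delocalized via C4a into the C4 carbonyl, expels fluoride to create the O1–C8a bond. The closest known reaction is the base-mediated intramolecular SNAr O-arylation of 1-(2-fluoroaryl)-1,3-diketones to flavones. Ring C of unit 1 closes in a six-membered addition–elimination mode, formally a 6-endo-trig conjugate attack on the C8a=C4a–C4=O unit. No stereocentre is formed. The step needs site selectivity on ring A and chemoselectivity among leaving groups and nucleophiles: fluorine marks the only carbon that can accept the oxygen, so a 6-aryl isomer cannot arise, and the two benzyloxy groups sit meta to C8a and do not oppose the attack. The unactivated C–Br bond of the central ring is inert to SNAr, and the benzyl cap on the central-ring oxygen removes the one internal nucleophile that could close a dibenzofuran onto the same C–F bond.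

Step 8
Reactants: 13 5,7-bis(benzyloxy)-8-[2-(benzyloxy)-5-bromophenyl]-2-[4-(benzyloxy)-3-methoxyphenyl]-4H-chromen-4-one
Product: 14 4-(benzyloxy)-3-{5,7-bis(benzyloxy)-2-[4-(benzyloxy)-3-methoxyphenyl]-4-oxo-4H-chromen-8-yl}benzaldehyde
Conditions: Pd(OAc)2, n-BuP(1-Ad)2, TMEDA, CO/H2 (1:1, 5 bar), toluene, 100 °C
Reagents that add atoms: carbon monoxide, [C-]#[O+]
Why: Palladium-catalysed reductive carbonylation (formylation) of an aryl bromide: oxidative addition, CO insertion and hydrogenolysis of the acyl–palladium, on a bromide para to an alkoxy group as in the standard bromoanisole substrates; the flavone and the benzyl ethers should be inert to this homogeneous catalyst.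

Step 9
Reactants: 15 2,4,6-trihydroxyacetophenone
Product: 16 1-[2,4-bis(benzyloxy)-6-hydroxyphenyl]ethan-1-one
Conditions: BnBr (2.1 equiv), K2CO3, DMF, rt
Reagents that add atoms: benzyl bromide, BrCc1ccccc1
Why: Williamson etherification that should stop at the dibenzyl ether, because the last hydroxyl is hydrogen-bonded to the acetyl carbonyl and is much less nucleophilic.

Step 10
Reactants: 14 4-(benzyloxy)-3-{5,7-bis(benzyloxy)-2-[4-(benzyloxy)-3-methoxyphenyl]-4-oxo-4H-chromen-8-yl}benzaldehyde; 16 1-[2,4-bis(benzyloxy)-6-hydroxyphenyl]ethan-1-one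
Product: 17 5,7-bis(benzyloxy)-8-{2-(benzyloxy)-5-[(E)-3-[2,4-bis(benzyloxy)-6-hydroxyphenyl]-3-oxoprop-1-en-1-yl]phenyl}-2-[4-(benzyloxy)-3-methoxyphenyl]-4H-chromen-4-one
Conditions: KOH (50% aq.), EtOH/THF, rt
Reagents that add atoms: none
Why: Claisen–Schmidt condensation of a non-enolizable, unhindered aryl aldehyde with the methyl ketone, the E1cB dehydration giving the conjugated E-chalcone; the electron-rich 5,7-dialkoxyflavone should tolerate hydroxide at ambient temperature.

Step 11
Reactants: 17 the (E)-chalcone named in step 10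
Product: 18 5,7-bis(benzyloxy)-8-{2-(benzyloxy)-5-[5,7-bis(benzyloxy)-4-oxo-4H-chromen-2-yl]phenyl}-2-[4-(benzyloxy)-3-methoxyphenyl]-4H-chromen-4-one
Conditions: I2 (cat.), DMSO, 130 °C
Reagents that add atoms: none
Why: I2/DMSO oxidative cyclization of a 2'-hydroxychalcone: oxa-Michael closure to the flavanone, α-iodination and loss of HI, with DMSO re-oxidizing HI to I2; the chalcone geometry is consumed and no stereocentre remains.

Step 12
Reactants: 18 the hexa-O-benzyl biflavone named in step 11
Product: 19 8-[5-(5,7-dihydroxy-4-oxo-4H-chromen-2-yl)-2-hydroxyphenyl]-5,7-dihydroxy-2-(4-hydroxy-3-methoxyphenyl)-4H-chromen-4-one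
Conditions: H2 (1 atm), 10% Pd/C, THF/MeOH, rt
Reagents that add atoms: none
Why: Catalytic hydrogenolysis should cleave all six benzylic C–O bonds while the aryl methyl ether and, under these mild conditions, the two chromone C2=C3 bonds remain.

Compound list
1 | 1-fluoro-3,5-dimethoxybenzene | COc1cc(F)cc(OC)c1 | starting material
2 | 4-bromo-2-iodoanisole (4-bromo-2-iodo-1-methoxybenzene) | COc1ccc(Br)cc1I | starting material
3 | (2-fluoro-4,6-dimethoxyphenyl)lithium (not isolated) | COc1cc(F)c([Li])c(OC)c1 | intermediate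
4 | (2-fluoro-4,6-dimethoxyphenyl)zinc chloride (not isolated) | COc1cc(F)c([Zn]Cl)c(OC)c1 | intermediate
5 | 5'-bromo-2-fluoro-2',4,6-trimethoxy-1,1'-biphenyl | COc1cc(F)c(-c2cc(Br)ccc2OC)c(OC)c1 | intermediate
6 | 1-[3-(5-bromo-2-methoxyphenyl)-2-fluoro-4,6-dimethoxyphenyl]ethan-1-one | CC(=O)c1c(F)c(-c2cc(Br)ccc2OC)c(OC)cc1OC | intermediate
7 | 1-[3-(5-bromo-2-hydroxyphenyl)-2-fluoro-4,6-dihydroxyphenyl]ethan-1-one | CC(=O)c1c(F)c(-c2cc(Br)ccc2O)c(O)cc1O | intermediate
8 | 1-[4,6-bis(benzyloxy)-3-(2-benzyloxy-5-bromophenyl)-2-fluorophenyl]ethan-1-one | CC(=O)c1c(F)c(-c2cc(Br)ccc2OCc2ccccc2)c(OCc2ccccc2)cc1OCc1ccccc1 | intermediate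
9 | methyl vanillate (methyl 4-hydroxy-3-methoxybenzoate) | COC(=O)c1ccc(O)c(OC)c1 | starting material
10 | methyl 4-(benzyloxy)-3-methoxybenzoate | COC(=O)c1ccc(OCc2ccccc2)c(OC)c1 | intermediate
11 | lithium enolate of ketone 8 (not isolated) | [Li]OC(=C)c1c(F)c(-c2cc(Br)ccc2OCc2ccccc2)c(OCc2ccccc2)cc1OCc1ccccc1 | intermediate
12 | 1-[4,6-bis(benzyloxy)-3-(2-benzyloxy-5-bromophenyl)-2-fluorophenyl]-3-(4-benzyloxy-3-methoxyphenyl)propane-1,3-dione | COc1cc(C(=O)CC(=O)c2c(F)c(-c3cc(Br)ccc3OCc3ccccc3)c(OCc3ccccc3)cc2OCc2ccccc2)ccc1OCc1ccccc1 | intermediate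
13 | 5,7-bis(benzyloxy)-8-[2-(benzyloxy)-5-bromophenyl]-2-[4-(benzyloxy)-3-methoxyphenyl]-4H-chromen-4-one | COc1cc(-c2cc(=O)c3c(OCc4ccccc4)cc(OCc4ccccc4)c(-c4cc(Br)ccc4OCc4ccccc4)c3o2)ccc1OCc1ccccc1 | intermediate
14 | 4-(benzyloxy)-3-{5,7-bis(benzyloxy)-2-[4-(benzyloxy)-3-methoxyphenyl]-4-oxo-4H-chromen-8-yl}benzaldehyde | COc1cc(-c2cc(=O)c3c(OCc4ccccc4)cc(OCc4ccccc4)c(-c4cc(C=O)ccc4OCc4ccccc4)c3o2)ccc1OCc1ccccc1 | intermediate
15 | 2,4,6-trihydroxyacetophenone | CC(=O)c1c(O)cc(O)cc1O | starting material
16 | 1-[2,4-bis(benzyloxy)-6-hydroxyphenyl]ethan-1-one | CC(=O)c1c(O)cc(OCc2ccccc2)cc1OCc1ccccc1 | intermediate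
17 | 5,7-bis(benzyloxy)-8-{2-(benzyloxy)-5-[(E)-3-[2,4-bis(benzyloxy)-6-hydroxyphenyl]-3-oxoprop-1-en-1-yl]phenyl}-2-[4-(benzyloxy)-3-methoxyphenyl]-4H-chromen-4-one | COc1cc(-c2cc(=O)c3c(OCc4ccccc4)cc(OCc4ccccc4)c(-c4cc(/C=C/C(=O)c5c(O)cc(OCc6ccccc6)cc5OCc5ccccc5)ccc4OCc4ccccc4)c3o2)ccc1OCc1ccccc1 | intermediate
18 | 5,7-bis(benzyloxy)-8-{2-(benzyloxy)-5-[5,7-bis(benzyloxy)-4-oxo-4H-chromen-2-yl]phenyl}-2-[4-(benzyloxy)-3-methoxyphenyl]-4H-chromen-4-one | COc1cc(-c2cc(=O)c3c(OCc4ccccc4)cc(OCc4ccccc4)c(-c4cc(-c5cc(=O)c6c(OCc7ccccc7)cc(OCc7ccccc7)cc6o5)ccc4OCc4ccccc4)c3o2)ccc1OCc1ccccc1 | intermediate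
19 | 8-[5-(5,7-dihydroxy-4-oxo-4H-chromen-2-yl)-2-hydroxyphenyl]-5,7-dihydroxy-2-(4-hydroxy-3-methoxyphenyl)-4H-chromen-4-one | COc1cc(-c2cc(=O)c3c(O)cc(O)c(-c4cc(-c5cc(=O)c6c(O)cc(O)cc6o5)ccc4O)c3o2)ccc1O | target

Total step count: 12.
Longest linear sequence: 10 steps (steps 1, 2, 3, 4, 6, 7, 8, 10, 11, 12); steps 5 and 9 are one-step side branches.

Steps most likely to fail

Step 1. Metalation may occur in part between the two methoxy groups, the aryllithium may lose LiF before it is zincated, the doubly ortho-substituted zinc reagent may transmetalate slowly, or the product bromide may couple a second time. Fallback, setting out from 1: electrophilic iodination with N-iodosuccinimide (cat. CF3CO2H, MeCN), directed para to one methoxy and ortho to fluorine, would give 1-fluoro-2-iodo-3,5-dimethoxybenzene F1. Suzuki–Miyaura coupling of this iodide with purchased (5-bromo-2-methoxyphenyl)boronic acid (COc1ccc(Br)cc1B(O)O; Pd(PPh3)4, K2CO3, dioxane/water, 80 °C), in which oxidative addition selects C–I over C–Br, comes back to the route at 5.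

Step 8. The aryl–palladium intermediate may be reduced before CO inserts (hydrodebromination), or the catalyst may be deactivated by the chelating, poorly soluble substrate. Fallback, setting out from 13: base-free Stille coupling with tributyl(vinyl)stannane (Pd(PPh3)4, toluene, 100 °C) would give 5,7-bis(benzyloxy)-8-[2-(benzyloxy)-5-ethenylphenyl]-2-[4-(benzyloxy)-3-methoxyphenyl]-4H-chromen-4-one F2. Lemieux–Johnson cleavage of its terminal alkene (OsO4 cat., NaIO4, 2,6-lutidine, dioxane/water), which should leave the electron-poor chromone double bond alone, comes back to the route at 14.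

Step 10. Hydroxide may add to C2 of the finished flavone and open ring C, followed by retro-Claisen fragmentation, while the hindered, deprotonated ketone condenses slowly. Fallback, setting out from 14 and 16: a hydroxide-free directed aldol, in which 16 is converted with LiN(SiMe3)2 (2.2 equiv, THF, −78 °C) into its phenoxide–enolate dianion and added to the aldehyde of 14, would give the racemic β-hydroxy ketone 5,7-bis(benzyloxy)-8-{2-(benzyloxy)-5-[3-[2,4-bis(benzyloxy)-6-hydroxyphenyl]-1-hydroxy-3-oxopropyl]phenyl}-2-[4-(benzyloxy)-3-methoxyphenyl]-4H-chromen-4-one F3. Acid-catalysed dehydration (TsOH cat., toluene, 60 °C) comes back to the route at 17.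

Further compounds
F1 | step 1 | 1-fluoro-2-iodo-3,5-dimethoxybenzene | COc1cc(F)c(I)c(OC)c1
F2 | step 8 | 5,7-bis(benzyloxy)-8-[2-(benzyloxy)-5-ethenylphenyl]-2-[4-(benzyloxy)-3-methoxyphenyl]-4H-chromen-4-one | COc1cc(-c2cc(=O)c3c(OCc4ccccc4)cc(OCc4ccccc4)c(-c4cc(C=C)ccc4OCc4ccccc4)c3o2)ccc1OCc1ccccc1
F3 | step 10 | 5,7-bis(benzyloxy)-8-{2-(benzyloxy)-5-[3-[2,4-bis(benzyloxy)-6-hydroxyphenyl]-1-hydroxy-3-oxopropyl]phenyl}-2-[4-(benzyloxy)-3-methoxyphenyl]-4H-chromen-4-one (racemic) | COc1cc(-c2cc(=O)c3c(OCc4ccccc4)cc(OCc4ccccc4)c(-c4cc(C(O)CC(=O)c5c(O)cc(OCc6ccccc6)cc5OCc5ccccc5)ccc4OCc4ccccc4)c3o2)ccc1OCc1ccccc1
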